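Start from an invariant. In the alpha run, which is this very flask followed so far, starting material plus target stays at the charge within the scatter, 100% at 120 min. Target therefore takes up what the starting material loses, and the second substrate, never read, is what remains to account for.

| flask | starting material | second substrate | precatalyst | temperature | remark | time |
|---|---|---|---|---|---|---|
| alpha | 10 mM | 10.5 mM | 1.1 µM | 37 °C | the very flask that is asked about, followed so far |  |
| beta | 5 mM | 10.5 mM | 1.1 µM | 43 °C | run made earlier |  |
| flask | 10 mM | 10.5 mM | 1.1 µM | 37 °C |  | 2.5 h |

- alpha (time / min: target / %, starting material / %): 10.0: 19.5, 80.5; 15.0: 21.0, 79.1; 25.0: 22.1, 77.6; 40.0: 22.8, 77.4; 80.0: 22.5, 77.3; 120: 22.9, 77.6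
- beta (time / min: target / %, starting material / %): 0.250: 0.9, 99.0; 0.417: 0.6, 99.1; 0.667: 1.4, 97.8; 1.33: 4.1, 95.9; 2.00: 6.3, 93.7; 3.00: 8.5, 91.7

(standard deviation of a reading: 0.3 percentage points)

- target that was removed still counts
- additions bring no volume worth counting

- Monday's: at 2.5 h raise the temperature by 10 K, then wait 2.5 h
- Friday's: at 2.5 h add precatalyst, 100% of the amount charged, then wait 2.5 h
- Tuesday's: at 2.5 h take out 90% of the target then present, then wait 2.5 h
- Sunday's: at 2.5 h add second substrate, 100% of the amount charged, then wait 2.5 h
- Wednesday's: change nothing and wait 2.5 h more

- target, in percent of the starting material first charged, at 2.5 h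
- which option adds most target ("none" when 2 percentage points or less is all one gets) (Monday's / Friday's / Tuesday's / Sunday's / Wednesday's / none)
- target present, with what was taken out counted in, in percent of the starting material first charged, after Sunday's
- target present, with what was taken out counted in, in percent of the starting material first charged, after Wednesday's

Average the last three alpha readings: target levels at 22.7% of the starting material, which is 21.7% of the second substrate charged. Call this fraction, target made per second substrate charged, the capture share. Take one second substrate per target as the zero of the scale: full conversion of the starting material then captures 95.2%, and on that scale, with nothing else taking second substrate, 78.3% of it would still stand in alpha.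

Now compare beta, which has the same second substrate charge, half the starting material, and a hotter bath. Its capture share is 4.05% at its last reading, and it gained 2.2 percentage points in the last 1.00 min, so beta is simply still climbing when its readings end. Alpha averaged a faster climb over its first 10.0 min than over the next 5.00 min, while its starting material moved from 80.5% to 79.1%. That loss of starting material is small beside the slowing of the climb, so look elsewhere for what stopped alpha.

Suppose the second substrate left by a path these columns cannot show. Then the capture share is what one charge buys, and a second equal charge buys no more. This reckoning is ours, and an estimate: it backs Sunday's, with 45.5% of target as its upper figure.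

The forecast differs on the choice. It gives 22.7% now, 22.7% after Wednesday's, and 23% after Sunday's (up to 34%), and it picks Friday's, holding that “fresh precatalyst should restart conversion”.

The flask gives 22.6% now, 22.6% after Wednesday's and 33.8% after Sunday's. The best option is Sunday's, adding 11 points against 0 points for Friday's.

    starting material + free enzyme ⇌ starting complex (K = 23.0 M⁻¹, k = 6.20 × 10⁵ M⁻¹ s⁻¹, Ea = 21.0 kJ mol⁻¹, ΔH = −68.0 kJ mol⁻¹)
    second substrate + precatalyst → free enzyme + spent reagent (k = 1.00 M⁻¹ s⁻¹, Ea = 53.0 kJ mol⁻¹)
    2 second substrate → self-condensation product (k = 0.840 M⁻¹ s⁻¹, Ea = 49.0 kJ mol⁻¹)
    second substrate + starting complex ⇌ ternary complex (K = 140 M⁻¹, k = 91000 M⁻¹ s⁻¹, Ea = 12.0 kJ mol⁻¹, ΔH = −38.0 kJ mol⁻¹)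
    free enzyme → unfolded enzyme (k = 3.50 × 10⁻⁴ s⁻¹, Ea = 181 kJ mol⁻¹)
    ternary complex → free enzyme + target (k = 210 s⁻¹, Ea = 62.0 kJ mol⁻¹)
    (constants at 37 °C)

At 150 min this flask holds 0% of its second substrate, the limiting reagent although charged in excess. Its 4.12 mM of self-condensation product, two second substrate each, accounts for 78.5% of that charge beside the capture share of 21.7%. Sunday's second charge captures 10.7% of itself, half of what the first charge captured by 150 min. The neighbour charged with 18 mM of second substrate has 1.80 equiv, so an unchanged capture share gives target at 39.0% of the starting material. That neighbour gives 28.6%, a capture share of 15.9%, and its 7.57 mM of self-condensation product accounts for 84.1% of its charge.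

(The runs are calculated on assumed constants.)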